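**Strategy.** The lower (catechin) unit is not taken from the chiral pool but assembled. Its dihydropyran ring C is disconnected across C3–C4 and O1–C2 to an o-quinone methide of the phloroglucinol ring A and an (E)-enol ester that already carries ring B and the 4-benzyloxybenzoate. One catalytic asymmetric oxa-[4+2] cycloaddition closes ring C by forming the C4(H2)–C3(H)(O-acyl) bond, sets C2 and C3 trans, and installs the ester. The step exploits the ortho relationship of the C4 methylene and O1 on the electron-rich ring A, and the donor 3,4-dioxygenated ring B that dictates regiochemistry. The adduct is then joined at C8 to a C4-activated epicatechin, and nine benzyl ethers are removed.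

Key step: step 6

Assumption: the enantiomer of the chiral phosphoric acid that gives the (2R,3S) series in step 6 is to be chosen in a first screen, and any residual minor enantiomer of 11 is removed as a diastereomer after step 9. Compounds 1, 2, 5, 7 and 12 are taken as catalogue materials.

Step 1
Reactants: 1 3,4-bis(benzyloxy)benzaldehyde; 2 bis(4,4,5,5-tetramethyl-1,3,2-dioxaborolan-2-yl)methane
Product: 3 (E)-2-{2-[3,4-bis(benzyloxy)phenyl]ethenyl}-4,4,5,5-tetramethyl-1,3,2-dioxaborolane
Conditions: 2 (1.2 equiv), LiTMP (lithium 2,2,6,6-tetramethylpiperidide, 1.2 equiv), THF, 0 °C; then 1, −78 °C → rt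
Reagents that add atoms: none
Why: Boron-Wittig olefination, in which the α-boryl carbanion of 2 adds to the aldehyde and syn B–O elimination should give the (E)-alkenylboronate, the geometry that later becomes the 2,3-trans relationship.

Step 2
Reactants: 3 (E)-alkenyl pinacol boronate
Product: 4 potassium (E)-{2-[3,4-bis(benzyloxy)phenyl]ethenyl}trifluoroborate
Conditions: KHF2 (aq., 4 equiv), MeOH, rt; precipitation from acetone/Et2O
Reagents that add atoms: potassium hydrogen difluoride, [K+].[F-].F
Why: Boronate-to-trifluoroborate exchange with KHF2 retains the alkene geometry and should give a crystalline salt that is purified without chromatography.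

Step 3
Reactants: 4 potassium (E)-alkenyltrifluoroborate; 5 4-(benzyloxy)benzoic acid
Product: 6 (E)-2-[3,4-bis(benzyloxy)phenyl]ethenyl 4-(benzyloxy)benzoate
Conditions: CuBr (10 mol %), DMAP (20 mol %), 4 Å MS, O2 (1 atm), CH2Cl2/MeCN, 40 °C
Reagents that add atoms: none
Why: Copper-catalysed oxidative C–O coupling (Chan–Lam type) of an alkenyltrifluoroborate with a carboxylic acid transfers the alkenyl group with retention of the E geometry and tolerates benzyl ethers.

Step 4
Reactants: 7 2,4,6-trihydroxybenzaldehyde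
Product: 8 2,4-bis(benzyloxy)-6-hydroxybenzaldehyde
Conditions: BnBr (2.1 equiv), K2CO3 (2.2 equiv), DMF, 0 °C → rt
Reagents that add atoms: benzyl bromide, BrCc1ccccc1
Why: Williamson etherification, in which the acidic 4-OH and one ortho-OH are alkylated while the remaining ortho-OH, hydrogen-bonded to the formyl group, is the least nucleophilic and stays free to become O1.

Step 5
Reactants: 8 2,4-bis(benzyloxy)-6-hydroxybenzaldehyde
Product: 9 3,5-bis(benzyloxy)-2-(hydroxymethyl)phenol
Conditions: NaBH4, THF/MeOH, 0 °C; aq. NH4Cl work-up, used without storage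
Reagents that add atoms: none
Why: Borohydride reduction of the salicylaldehyde gives the 2-hydroxybenzyl alcohol, the latent o-quinone methide, without touching the benzyl ethers.

Step 6
Reactants: 9 3,5-bis(benzyloxy)-2-(hydroxymethyl)phenol; 6 (E)-2-[3,4-bis(benzyloxy)phenyl]ethenyl 4-(benzyloxy)benzoate
Product: 11 (2R,3S)-5,7-bis(benzyloxy)-2-[3,4-bis(benzyloxy)phenyl]-3,4-dihydro-2H-chromen-3-yl 4-(benzyloxy)benzoate, via o-quinone methide 10 (not isolated)
Conditions: TRIP [3,3'-bis(2,4,6-triisopropylphenyl)-1,1'-binaphthyl-2,2'-diyl hydrogen phosphate] (10 mol %) of the enantiomeric series that gives (2R,3S)-11, 6 (1.5 equiv), 5 Å MS, toluene, 0 °C → rt, slow addition of 9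
Reagents that add atoms: none
Why: Proposed new method: the acid ionises 9 with loss of water to the o-quinone methide 10, held as a hydrogen-bonded pair with the chiral phosphate, and 10 adds to 6 in an inverse-electron-demand oxa-[4+2] (hetero-Diels–Alder) cycloaddition; the closest known reactions are thermal and Brønsted acid-catalysed o-quinone methide/styrene cycloadditions to flavans and chiral phosphoric acid-catalysed [4+2] cycloadditions of in situ o-quinone methides with electron-rich alkenes, none of which has used a β-acyloxystyrene. Ring C is closed as an intermolecular six-membered annulation, concerted but asynchronous, in which the exocyclic CH2 of 10 (future C4) bonds to the acyloxy-bearing alkene carbon (future C3) ahead of the bond between the carbonyl oxygen (O1) and the benzylic carbon (future C2). The regiochemistry should be secured by the 3,4-dialkoxyphenyl group, a far stronger cation-stabilising donor than the acyloxy group, so that positive charge develops at the carbon that ends up on O1. The 2,3-trans relationship follows from suprafacial addition across the E alkene, and is also the diequatorial outcome should the addition be stepwise. The absolute configuration (2R,3S) has no substrate element to rely on and must come from the chiral phosphate, which binds the carbonyl oxygen of 10 and leaves one enantiotopic face of 6 open. Chemoselectivity over self-condensation of the nucleophilic phloroglucinol ring is sought by slow addition of 9 to excess 6 and by sieves that protect the enol ester from hydrolysis.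

Step 7
Reactants: 12 (−)-epicatechin, (2R,3R)
Product: 13 5,7,3',4'-tetra-O-benzyl-(−)-epicatechin
Conditions: BnBr (4.4 equiv), K2CO3, DMF, 0 °C → rt, Ar
Reagents that add atoms: benzyl bromide, BrCc1ccccc1
Why: Williamson etherification of the four phenols, far more acidic than the secondary 3-OH, leaves the C3 hydroxyl free and the chiral-pool (2R,3R) centres untouched.

Step 8
Reactants: 13 5,7,3',4'-tetra-O-benzyl-(−)-epicatechin
Product: 14 5,7,3',4'-tetra-O-benzyl-4β-(2-ethoxyethoxy)-(−)-epicatechin (3,4-trans, 3-OH free)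
Conditions: DDQ (2 equiv), 2-ethoxyethanol (5 equiv), CH2Cl2, rt
Reagents that add atoms: 2-ethoxyethanol, CCOCCO
Why: DDQ benzylic oxidation (hydride abstraction at C4 next to the electron-rich ring A) gives a C4 cation that is captured by 2-ethoxyethanol trans to the 3-OH, installing the leaving group for the fragment union; either C4 epimer would serve.

Step 9
Reactants: 14 4β-(2-ethoxyethoxy) epicatechin electrophile; 11 benzylated catechin 3-O-(4-benzyloxybenzoate)
Product: 15 nona-O-benzyl derivative of the target (upper 3-OH free)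
Conditions: 11 (3 equiv, excess recovered), Me3SiOTf (0.2 equiv), CH2Cl2, −78 °C; Et3N quench
Reagents that add atoms: none
Why: Lewis acid-promoted Friedel–Crafts alkylation by a flavan-4-yl cation, which should be attacked by C8 of 11 (more nucleophilic and less hindered than C6) on the face trans to the neighbouring 3-OH, setting the upper C4 as 4β (R); excess 11 suppresses oligomerisation, and a diastereomer derived from any ent-11 is removed here by chromatography.

Step 10
Reactants: 15 nona-O-benzyl dimer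
Product: 16 CNP0288594.1
Conditions: H2 (1 atm), Pd(OH)2/C, THF/MeOH/H2O, rt
Reagents that add atoms: none
Why: Hydrogenolysis of the nine benzyl ethers under neutral conditions should free all phenols without cleaving the aryl ester, the doubly benzylic C4–C8 bond or the flavan C2–O bonds.

**Compound list**

1 | 3,4-bis(benzyloxy)benzaldehyde | O=Cc1ccc(OCc2ccccc2)c(OCc2ccccc2)c1 | starting material
2 | bis(4,4,5,5-tetramethyl-1,3,2-dioxaborolan-2-yl)methane | CC1(C)OB(CB2OC(C)(C)C(C)(C)O2)OC1(C)C | starting material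
3 | (E)-2-{2-[3,4-bis(benzyloxy)phenyl]ethenyl}-4,4,5,5-tetramethyl-1,3,2-dioxaborolane | CC1(C)OB(/C=C/c2ccc(OCc3ccccc3)c(OCc3ccccc3)c2)OC1(C)C | intermediate
4 | potassium (E)-{2-[3,4-bis(benzyloxy)phenyl]ethenyl}trifluoroborate | [K+].F[B-](F)(F)/C=C/c1ccc(OCc2ccccc2)c(OCc2ccccc2)c1 | intermediate
5 | 4-(benzyloxy)benzoic acid | OC(=O)c1ccc(OCc2ccccc2)cc1 | starting material
6 | (E)-2-[3,4-bis(benzyloxy)phenyl]ethenyl 4-(benzyloxy)benzoate | O=C(O/C=C/c1ccc(OCc2ccccc2)c(OCc2ccccc2)c1)c1ccc(OCc2ccccc2)cc1 | intermediate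
7 | 2,4,6-trihydroxybenzaldehyde | O=Cc1c(O)cc(O)cc1O | starting material
8 | 2,4-bis(benzyloxy)-6-hydroxybenzaldehyde | O=Cc1c(O)cc(OCc2ccccc2)cc1OCc1ccccc1 | intermediate
9 | 3,5-bis(benzyloxy)-2-(hydroxymethyl)phenol | OCc1c(O)cc(OCc2ccccc2)cc1OCc1ccccc1 | intermediate
10 | 3,5-bis(benzyloxy)-6-methylidenecyclohexa-2,4-dien-1-one (o-quinone methide) | C=C1C(=O)C=C(OCc2ccccc2)C=C1OCc1ccccc1 | intermediate
11 | (2R,3S)-5,7-bis(benzyloxy)-2-[3,4-bis(benzyloxy)phenyl]-3,4-dihydro-2H-chromen-3-yl 4-(benzyloxy)benzoate | O=C(O[C@H]1Cc2c(OCc3ccccc3)cc(OCc3ccccc3)cc2O[C@@H]1c1ccc(OCc2ccccc2)c(OCc2ccccc2)c1)c1ccc(OCc2ccccc2)cc1 | intermediate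
12 | (−)-epicatechin, (2R,3R) | O[C@@H]1Cc2c(O)cc(O)cc2O[C@@H]1c1ccc(O)c(O)c1 | starting material
13 | 5,7,3',4'-tetra-O-benzyl-(−)-epicatechin | O[C@@H]1Cc2c(OCc3ccccc3)cc(OCc3ccccc3)cc2O[C@@H]1c1ccc(OCc2ccccc2)c(OCc2ccccc2)c1 | intermediate
14 | 5,7,3',4'-tetra-O-benzyl-4β-(2-ethoxyethoxy)-(−)-epicatechin | CCOCCO[C@H]1c2c(OCc3ccccc3)cc(OCc3ccccc3)cc2O[C@H](c2ccc(OCc3ccccc3)c(OCc3ccccc3)c2)[C@@H]1O | intermediate
15 | nona-O-benzyl derivative of the target | O=C(O[C@H]1Cc2c(OCc3ccccc3)cc(OCc3ccccc3)c([C@H]3c4c(OCc5ccccc5)cc(OCc5ccccc5)cc4O[C@H](c4ccc(OCc5ccccc5)c(OCc5ccccc5)c4)[C@@H]3O)c2O[C@@H]1c1ccc(OCc2ccccc2)c(OCc2ccccc2)c1)c1ccc(OCc2ccccc2)cc1 | intermediate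
16 | CNP0288594.1 | O=C(O[C@H]1Cc2c(O)cc(O)c([C@H]3c4c(O)cc(O)cc4O[C@H](c4ccc(O)c(O)c4)[C@@H]3O)c2O[C@@H]1c1ccc(O)c(O)c1)c1ccc(O)cc1 | target

**Step count.** Total: 10 steps. Longest linear sequence: 6 steps (steps 1, 2, 3, 6, 9, 10).

**Steps most likely to fail**

1. Step 6 (proposed new method). The risks are weak enantiofacial discrimination by the phosphate on a dienophile with no hydrogen-bond donor, sluggish addition of the acyloxy-deactivated styrene to the stabilised quinone methide, and competing self-alkylation of the phloroglucinol ring. The fallback uses known chemistry, keeps the closure of ring C between C3 and C4, sets out from 8 and 1 and returns at 11. Wittig methylenation of 8 (Ph3PCH3Br, KOtBu, THF) should give 3,5-bis(benzyloxy)-2-ethenylphenol F1. In parallel, Horner–Wadsworth–Emmons olefination of 1 (triethyl phosphonoacetate, NaH) should give ethyl (E)-3-[3,4-bis(benzyloxy)phenyl]prop-2-enoate F2. Reduction with i-Bu2AlH gives (E)-3-[3,4-bis(benzyloxy)phenyl]prop-2-en-1-ol F3, and ClCO2Me/pyridine gives (E)-3-[3,4-bis(benzyloxy)phenyl]prop-2-enyl methyl carbonate F4. Iridium-catalysed asymmetric allylic etherification of F1 with F4 ([Ir(cod)Cl]2, BINOL-derived chiral phosphoramidite ligand of the antipode that gives the S ether, base, THF) sets C2 in the branched (S)-1-[3,4-bis(benzyloxy)phenyl]prop-2-enyl 3,5-bis(benzyloxy)-2-ethenylphenyl ether F5. Ring-closing metathesis with the second-generation Grubbs catalyst, (H2IMes)(PCy3)Cl2Ru=CHPh, forms the C3=C4 bond in (S)-5,7-bis(benzyloxy)-2-[3,4-bis(benzyloxy)phenyl]-2H-chromene F6. Hydroboration–oxidation (BH3·SMe2, then NaOH/H2O2) anti to the C2 aryl group gives 5,7,3',4'-tetra-O-benzyl-(+)-catechin F7. Esterification with 5 (EDC, DMAP, CH2Cl2) returns to 11.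

2. Step 9. The risks are oligomerisation, because electrophile and product both keep nucleophilic ring-A positions, and erosion of C8 over C6 selectivity. The fallback blocks the competing site; it sets out from 13 and returns at 16. Bromination of 13 (NBS, CH2Cl2, −78 °C) should give 8-bromo-5,7,3',4'-tetra-O-benzyl-(−)-epicatechin F8. DDQ/2-ethoxyethanol then gives 8-bromo-5,7,3',4'-tetra-O-benzyl-4β-(2-ethoxyethoxy)-(−)-epicatechin F9. Because F9 cannot self-condense at C8, it is coupled with an equimolar amount of 11 (Me3SiOTf, CH2Cl2, −78 °C) to give the 8-bromo nona-O-benzyl dimer F10. Hydrogenolysis (H2, Pd(OH)2/C, Et3N, THF/MeOH/H2O) removes the bromine together with the benzyl groups to give 16.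

3. Step 3. The risks are protodeboronation or homocoupling of the electron-rich alkenylborate and partial loss of the E geometry during copper turnover. The fallback sets out from 1 and returns at 6. Ohira–Bestmann homologation of 1 (dimethyl (1-diazo-2-oxopropyl)phosphonate, K2CO3, MeOH) should give 1,2-bis(benzyloxy)-4-ethynylbenzene F11. Ruthenium-catalysed anti-Markovnikov addition of 5 ([(p-cymene)RuCl2]2, P(4-ClC6H4)3, DMAP, toluene, 60 °C) gives (Z)-2-[3,4-bis(benzyloxy)phenyl]ethenyl 4-(benzyloxy)benzoate F12. Thermodynamic Z-to-E isomerisation (catalytic I2 or PhSSPh, visible light) then gives 6.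

**Further compounds**

F1 | step 6 | 3,5-bis(benzyloxy)-2-ethenylphenol | C=Cc1c(O)cc(OCc2ccccc2)cc1OCc1ccccc1
F2 | step 6 | ethyl (E)-3-[3,4-bis(benzyloxy)phenyl]prop-2-enoate | CCOC(=O)/C=C/c1ccc(OCc2ccccc2)c(OCc2ccccc2)c1
F3 | step 6 | (E)-3-[3,4-bis(benzyloxy)phenyl]prop-2-en-1-ol | OC/C=C/c1ccc(OCc2ccccc2)c(OCc2ccccc2)c1
F4 | step 6 | (E)-3-[3,4-bis(benzyloxy)phenyl]prop-2-enyl methyl carbonate | COC(=O)OC/C=C/c1ccc(OCc2ccccc2)c(OCc2ccccc2)c1
F5 | step 6 | (S)-1-[3,4-bis(benzyloxy)phenyl]prop-2-enyl 3,5-bis(benzyloxy)-2-ethenylphenyl ether | C=C[C@H](Oc1cc(OCc2ccccc2)cc(OCc2ccccc2)c1C=C)c1ccc(OCc2ccccc2)c(OCc2ccccc2)c1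
F6 | step 6 | (S)-5,7-bis(benzyloxy)-2-[3,4-bis(benzyloxy)phenyl]-2H-chromene | C1=Cc2c(OCc3ccccc3)cc(OCc3ccccc3)cc2O[C@@H]1c1ccc(OCc2ccccc2)c(OCc2ccccc2)c1
F7 | step 6 | 5,7,3',4'-tetra-O-benzyl-(+)-catechin, (2R,3S) | O[C@H]1Cc2c(OCc3ccccc3)cc(OCc3ccccc3)cc2O[C@@H]1c1ccc(OCc2ccccc2)c(OCc2ccccc2)c1
F8 | step 9 | 8-bromo-5,7,3',4'-tetra-O-benzyl-(−)-epicatechin | O[C@@H]1Cc2c(OCc3ccccc3)cc(OCc3ccccc3)c(Br)c2O[C@@H]1c1ccc(OCc2ccccc2)c(OCc2ccccc2)c1
F9 | step 9 | 8-bromo-5,7,3',4'-tetra-O-benzyl-4β-(2-ethoxyethoxy)-(−)-epicatechin | CCOCCO[C@H]1c2c(OCc3ccccc3)cc(OCc3ccccc3)c(Br)c2O[C@H](c2ccc(OCc3ccccc3)c(OCc3ccccc3)c2)[C@@H]1O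
F10 | step 9 | 8-bromo nona-O-benzyl dimer | O=C(O[C@H]1Cc2c(OCc3ccccc3)cc(OCc3ccccc3)c([C@H]3c4c(OCc5ccccc5)cc(OCc5ccccc5)c(Br)c4O[C@H](c4ccc(OCc5ccccc5)c(OCc5ccccc5)c4)[C@@H]3O)c2O[C@@H]1c1ccc(OCc2ccccc2)c(OCc2ccccc2)c1)c1ccc(OCc2ccccc2)cc1
F11 | step 3 | 1,2-bis(benzyloxy)-4-ethynylbenzene | C#Cc1ccc(OCc2ccccc2)c(OCc2ccccc2)c1
F12 | step 3 | (Z)-2-[3,4-bis(benzyloxy)phenyl]ethenyl 4-(benzyloxy)benzoate | O=C(O/C=C\c1ccc(OCc2ccccc2)c(OCc2ccccc2)c1)c1ccc(OCc2ccccc2)cc1
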